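**Retrosynthetic overview**

1. The strategy rests on the O1–C5 bond of the γ-lactone (ring A: O1, C2, C3, C4, C5), with the C4 carboxyl and the C5 pentadecyl chain cis. C2–C5 are read as the four carbons of a cis-2-alkyl-3-phenylcyclobutanone, O1 is inserted between C2 and C5 by Baeyer–Villiger ring expansion, and phenyl stands for the C4 carboxyl.
2. After the ring expansion: phenyl → CO2H (RuO4), C3 exo-methylene by carboxylation and decarboxylative Mannich reaction, desilylation last.
3. The cis-cyclobutanone is traced back through the cyclobutanol (hydroxyl-directed hydrogenation) and the cyclobutenol (CBS reduction) to a 2-alkyl-3-phenylcyclobut-2-enone. This is preferred to an enantioselective ketene-type [2+2] on the Z-alkene, whose facial control on an acyclic styrene is not dependable.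
4. The cyclobutenone comes from dichloroketene [2+2] addition to a 1-phenylalk-1-yne and zinc dechlorination; the alkyne comes from phenylacetylene, 12-bromododecan-1-ol and (S)-propylene oxide (source of the side-chain carbinol).
5. Ring order: the four-membered carbocycle first (step 5), then its expansion to lactone ring A (step 10), the only ring of the target.

Key step: step 10

Remark: the lactone is numbered O1, C2 (C=O), C3, C4, C5, and TBSO means tert-butyldimethylsilyloxy. The sense of induction in step 7 is assigned on the usual oxazaborolidine model with the substituted alkenyl flank as the large group; the antipodal catalyst would be used should the model not hold.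

**Route**

Step 1
Reactants: 1 phenylacetylene, 2 12-bromododecan-1-ol
Product: 4 14-phenyltetradec-13-yn-1-ol, via lithium phenylacetylide 3 (not isolated)
Conditions: 1 (2.3 equiv), n-BuLi (2.2 equiv), THF, −78 °C; then 2, DMPU, −78 → 40 °C; then H2O
Reagents that add atoms: none
Why: Acetylide alkylation (SN2) of a primary bromide; the first equivalent of 3 only deprotonates the hydroxyl, and the resulting lithium alkoxide is a far poorer nucleophile than the acetylide in THF–DMPU, so no protecting group should be needed.

Step 2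
Reactants: 4 14-phenyltetradec-13-yn-1-ol
Product: 5 (14-bromotetradec-1-yn-1-yl)benzene
Conditions: CBr4, PPh3, CH2Cl2, 0 °C → rt
Reagents that add atoms: carbon tetrabromide, BrC(Br)(Br)Br
Why: Appel bromination of a primary alcohol through the alkoxyphosphonium salt; the internal aryl alkyne is inert.

Step 3
Reactants: 5 (14-bromotetradec-1-yn-1-yl)benzene, 6 (S)-propylene oxide [(2S)-2-methyloxirane]
Product: 8 (2S)-17-phenylheptadec-16-yn-2-ol, via alkylmagnesium bromide 7 (not isolated)
Conditions: Mg, THF, 40 °C; then CuI (10 mol %), 6, THF, −30 → 0 °C; then H2O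
Reagents that add atoms: none
Why: Copper-catalysed Grignard opening of a terminal epoxide at its CH2 carbon; the stereocentre of 6 is not touched and becomes the (S)-carbinol of the side chain.

Step 4
Reactants: 8 (2S)-17-phenylheptadec-16-yn-2-ol
Product: 9 tert-butyl(dimethyl){[(2S)-17-phenylheptadec-16-yn-2-yl]oxy}silane
Conditions: TBSCl, imidazole, DMF, rt
Reagents that add atoms: tert-butyldimethylsilyl chloride, CC(C)(C)[Si](C)(C)Cl
Why: Imidazole-promoted silylation of a secondary alcohol; the TBS ether is chosen because it should survive the organozinc, borane, peracid and RuO4 steps and leaves under acidic fluoride at the end.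

Step 5
Reactants: 9 tert-butyl(dimethyl){[(2S)-17-phenylheptadec-16-yn-2-yl]oxy}silane
Product: 10 4,4-dichloro-2-[(14S)-14-(TBSO)pentadecyl]-3-phenylcyclobut-2-en-1-one
Conditions: Cl3CCOCl, Zn–Cu couple, Et2O–DME, rt → 35 °C
Reagents that add atoms: trichloroacetyl chloride, ClC(=O)C(Cl)(Cl)Cl
Why: Ketene–alkyne [2+2] cycloaddition with dichloroketene made in situ; the ketene carbonyl carbon bonds to the alkyl-bearing alkyne carbon so that positive charge develops on the aryl-bearing carbon, which places CCl2 next to C–Ph and the chain next to C=O, and DME ties up ZnCl2 to protect the silyl ether.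

Step 6
Reactants: 10 4,4-dichloro-2-[(14S)-14-(TBSO)pentadecyl]-3-phenylcyclobut-2-en-1-one
Product: 11 2-[(14S)-14-(TBSO)pentadecyl]-3-phenylcyclobut-2-en-1-one
Conditions: Zn dust, AcOH, TMEDA, EtOH, 0 °C → rt
Reagents that add atoms: none
Why: Reductive dechlorination of an α,α-dichloroketone by zinc through the zinc enolate; the TMEDA–AcOH buffer should suppress ionisation and migration of the allylic chlorides and loss of the silyl ether.

Step 7
Reactants: 11 2-[(14S)-14-(TBSO)pentadecyl]-3-phenylcyclobut-2-en-1-one
Product: 12 (1S)-2-[(14S)-14-(TBSO)pentadecyl]-3-phenylcyclobut-2-en-1-ol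
Conditions: (R)-2-methyl-CBS-oxazaborolidine (20 mol %), BH3·SMe2, THF, −30 °C; then MeOH, H2O
Reagents that add atoms: none
Why: Corey–Bakshi–Shibata 1,2-reduction of a cyclic enone; the ketone should bind boron through the lone pair on the side of the ring CH2, away from the alkyl-substituted alkenyl flank, so hydride from the coordinated borane is delivered to one carbonyl face and the (1S) carbinol, the control element for step 8, is set by the catalyst.

Step 8
Reactants: 12 (1S)-2-[(14S)-14-(TBSO)pentadecyl]-3-phenylcyclobut-2-en-1-ol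
Product: 13 (1S,2S,3S)-2-[(14S)-14-(TBSO)pentadecyl]-3-phenylcyclobutan-1-ol
Conditions: H2 (1 atm), [Ir(cod)(PCy3)(py)]PF6 (5 mol %), CH2Cl2, 0 °C → rt
Reagents that add atoms: none
Why: Hydroxyl-directed homogeneous hydrogenation of a tetrasubstituted cyclic allylic alcohol; iridium binds the hydroxyl and the strained alkene on the same face, so both hydrogens add syn to OH, which makes the alkyl and phenyl groups cis to each other (future C5 and C4) and fixes their absolute configuration from the carbinol centre.

Step 9
Reactants: 13 (1S,2S,3S)-2-[(14S)-14-(TBSO)pentadecyl]-3-phenylcyclobutan-1-ol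
Product: 14 (2S,3S)-2-[(14S)-14-(TBSO)pentadecyl]-3-phenylcyclobutan-1-one
Conditions: Dess–Martin periodinane, NaHCO3, CH2Cl2, 0 °C; crude ketone used at once
Reagents that add atoms: none
Why: Dess–Martin oxidation of a secondary alcohol under bicarbonate buffer, mild and non-basic enough that the epimerisable α-stereocentre of the cis ketone should not equilibrate to trans.

Step 10
Reactants: 14 (2S,3S)-2-[(14S)-14-(TBSO)pentadecyl]-3-phenylcyclobutan-1-one
Product: 16 (4R,5S)-5-[(14S)-14-(TBSO)pentadecyl]-4-phenyloxolan-2-one, via Criegee adduct 15 (not isolated)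
Conditions: mCPBA, NaHCO3, CH2Cl2, 0 °C
Reagents that add atoms: 3-chloroperoxybenzoic acid, OOC(=O)c1cccc(Cl)c1
Why: Baeyer–Villiger oxidation: the peracid adds to the strained carbonyl C2 to give Criegee adduct 15, and the secondary ring carbon (future C5), antiperiplanar to the O–O bond, shifts from C2 to oxygen as 3-chlorobenzoate leaves. The closest known reaction type is the peracid ring expansion of 2-substituted cyclobutanones to 5-substituted γ-butyrolactones. Ring A (O1, C2, C3, C4, C5) is closed not by cyclisation but by a 1,2-shift that enlarges the four-membered ring by one oxygen and forms O1–C5. No stereocentre is created: C5 migrates with retention and C4 is a spectator, so the cis relation set in step 8 is carried over unchanged. The step needs migration of the substituted carbon in preference to the ring CH2, which the better ability of the secondary carbon to bear positive charge in the transition state secures, and it needs the α-stereocentre to survive, which the bicarbonate buffer and the strain-driven rate at 0 °C secure. Phenyl, the silyl ether and the saturated chain are inert to the peracid.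

Step 11
Reactants: 16 (4R,5S)-5-[(14S)-14-(TBSO)pentadecyl]-4-phenyloxolan-2-one
Product: 17 (2S,3S)-2-[(14S)-14-(TBSO)pentadecyl]-5-oxooxolane-3-carboxylic acid
Conditions: RuCl3·xH2O (5 mol %), NaIO4 (18 equiv), CCl4–MeCN–H2O, rt
Reagents that add atoms: sodium periodate, [Na+].[O-]I(=O)(=O)=O; water, O
Why: Ruthenium tetroxide arene degradation (Sharpless conditions): RuO4 formed in situ destroys the phenyl ring down to its ipso carbon, which remains as the C4 carboxyl, while C4 and C5 are not enolisable here and the lactone, chain and silyl ether should not be attacked.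

Step 12
Reactants: 17 (2S,3S)-2-[(14S)-14-(TBSO)pentadecyl]-5-oxooxolane-3-carboxylic acid
Product: 18 (2S,3S)-2-[(14S)-14-(TBSO)pentadecyl]-5-oxooxolane-3,4-dicarboxylic acid (C4 epimers, taken on crude)
Conditions: MeOMgOCO2Me (2 M in DMF), 130 °C; then cold aq. HCl
Reagents that add atoms: methyl magnesium carbonate, CO[Mg]OC(=O)OC
Why: Stiles carboxylation of the lactone α-carbon (C3 of ring A), driven by the magnesium chelate of the resulting β-carboxy lactone; C4–H lies α to a carboxylate anion and should not be removed, so the cis relation should hold, and loss of the silyl ether here would be harmless.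

Step 13
Reactants: 18 (2S,3S)-2-[(14S)-14-(TBSO)pentadecyl]-5-oxooxolane-3,4-dicarboxylic acid
Product: 20 (2S,3S)-2-[(14S)-14-(TBSO)pentadecyl]-4-methylidene-5-oxooxolane-3-carboxylic acid, via Mannich base 19 (not isolated)
Conditions: 37% aq. HCHO, PhNHMe, NaOAc, AcOH, rt
Reagents that add atoms: formaldehyde, C=O
Why: Decarboxylative Mannich methylenation: the malonic-type acid adds to the iminium ion from formaldehyde and N-methylaniline to give 19, which loses CO2 and the amine to leave the exocyclic C3=CH2 under conditions too weakly basic to move the alkene into the ring or to epimerise C4.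

Step 14
Reactants: 20 (2S,3S)-2-[(14S)-14-(TBSO)pentadecyl]-4-methylidene-5-oxooxolane-3-carboxylic acid
Product: 21 (2S,3S)-2-[(14S)-14-hydroxypentadecyl]-4-methylidene-5-oxooxolane-3-carboxylic acid
Conditions: 48% aq. HF, MeCN, 0 °C → rt
Reagents that add atoms: none
Why: Acidic fluoride desilylation; the α-methylene lactone and the free acid, which would suffer conjugate addition or alkene migration with basic fluoride or alkoxide, should be stable to aqueous HF in acetonitrile.

**Compound list**

1 | phenylacetylene | C#Cc1ccccc1 | starting material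
2 | 12-bromododecan-1-ol | OCCCCCCCCCCCCBr | starting material
3 | lithium phenylacetylide | [Li]C#Cc1ccccc1 | intermediate
4 | 14-phenyltetradec-13-yn-1-ol | OCCCCCCCCCCCCC#Cc1ccccc1 | intermediate
5 | (14-bromotetradec-1-yn-1-yl)benzene | BrCCCCCCCCCCCCC#Cc1ccccc1 | intermediate
6 | (S)-propylene oxide | C[C@H]1CO1 | starting material
7 | (14-phenyltetradec-13-yn-1-yl)magnesium bromide | Br[Mg]CCCCCCCCCCCCC#Cc1ccccc1 | intermediate
8 | (2S)-17-phenylheptadec-16-yn-2-ol | C[C@H](O)CCCCCCCCCCCCCC#Cc1ccccc1 | intermediate
9 | tert-butyl(dimethyl){[(2S)-17-phenylheptadec-16-yn-2-yl]oxy}silane | C[C@H](O[Si](C)(C)C(C)(C)C)CCCCCCCCCCCCCC#Cc1ccccc1 | intermediate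
10 | 4,4-dichloro-2-[(14S)-14-(tert-butyldimethylsilyloxy)pentadecyl]-3-phenylcyclobut-2-en-1-one | O=C1C(CCCCCCCCCCCCC[C@H](C)O[Si](C)(C)C(C)(C)C)=C(c2ccccc2)C1(Cl)Cl | intermediate
11 | 2-[(14S)-14-(tert-butyldimethylsilyloxy)pentadecyl]-3-phenylcyclobut-2-en-1-one | O=C1CC(c2ccccc2)=C1CCCCCCCCCCCCC[C@H](C)O[Si](C)(C)C(C)(C)C | intermediate
12 | (1S)-2-[(14S)-14-(tert-butyldimethylsilyloxy)pentadecyl]-3-phenylcyclobut-2-en-1-ol | C1[C@H](O)C(CCCCCCCCCCCCC[C@H](C)O[Si](C)(C)C(C)(C)C)=C1c1ccccc1 | intermediate
13 | (1S,2S,3S)-2-[(14S)-14-(tert-butyldimethylsilyloxy)pentadecyl]-3-phenylcyclobutan-1-ol (OH trans to the cis alkyl and phenyl groups) | C1[C@H](O)[C@@H](CCCCCCCCCCCCC[C@H](C)O[Si](C)(C)C(C)(C)C)[C@H]1c1ccccc1 | intermediate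
14 | (2S,3S)-2-[(14S)-14-(tert-butyldimethylsilyloxy)pentadecyl]-3-phenylcyclobutan-1-one (cis) | C1C(=O)[C@@H](CCCCCCCCCCCCC[C@H](C)O[Si](C)(C)C(C)(C)C)[C@H]1c1ccccc1 | intermediate
15 | Criegee adduct: (2S,3S)-1-hydroxy-2-[(14S)-14-(tert-butyldimethylsilyloxy)pentadecyl]-3-phenylcyclobutyl 3-chloroperoxybenzoate (C1 undefined) | C1C(O)(OOC(=O)c2cccc(Cl)c2)[C@@H](CCCCCCCCCCCCC[C@H](C)O[Si](C)(C)C(C)(C)C)[C@H]1c1ccccc1 | intermediate
16 | (4R,5S)-5-[(14S)-14-(tert-butyldimethylsilyloxy)pentadecyl]-4-phenyloxolan-2-one (cis) | C1C(=O)O[C@@H](CCCCCCCCCCCCC[C@H](C)O[Si](C)(C)C(C)(C)C)[C@H]1c1ccccc1 | intermediate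
17 | (2S,3S)-2-[(14S)-14-(tert-butyldimethylsilyloxy)pentadecyl]-5-oxooxolane-3-carboxylic acid (cis) | C1C(=O)O[C@@H](CCCCCCCCCCCCC[C@H](C)O[Si](C)(C)C(C)(C)C)[C@H]1C(=O)O | intermediate
18 | (2S,3S)-2-[(14S)-14-(tert-butyldimethylsilyloxy)pentadecyl]-5-oxooxolane-3,4-dicarboxylic acid (C4 epimers) | OC(=O)C1C(=O)O[C@@H](CCCCCCCCCCCCC[C@H](C)O[Si](C)(C)C(C)(C)C)[C@H]1C(=O)O | intermediate
19 | Mannich base: (2S,3S)-4-[(N-methylanilino)methyl]-2-[(14S)-14-(tert-butyldimethylsilyloxy)pentadecyl]-5-oxooxolane-3,4-dicarboxylic acid (C4 undefined) | OC(=O)C1(CN(C)c2ccccc2)C(=O)O[C@@H](CCCCCCCCCCCCC[C@H](C)O[Si](C)(C)C(C)(C)C)[C@H]1C(=O)O | intermediate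
20 | (2S,3S)-2-[(14S)-14-(tert-butyldimethylsilyloxy)pentadecyl]-4-methylidene-5-oxooxolane-3-carboxylic acid | C=C1C(=O)O[C@@H](CCCCCCCCCCCCC[C@H](C)O[Si](C)(C)C(C)(C)C)[C@H]1C(=O)O | intermediate
21 | (2S,3S)-2-[(14S)-14-hydroxypentadecyl]-4-methylidene-5-oxooxolane-3-carboxylic acid | C=C1C(=O)O[C@@H](CCCCCCCCCCCCC[C@H](C)O)[C@H]1C(=O)O | target

**Step count and risks**

Total: 14 steps. Longest linear sequence: 14 steps (1 and 2 to 21; 6 enters at step 3).

Steps most likely to fail:

1. Step 7 (CBS reduction). The catalyst may not tell the alkenyl flank of the four-membered ketone from the ring CH2 well enough, and the resulting loss of control over C4 and C5 relative to the remote carbinol could not be corrected by separation later. Fallback for step 7, from 11 back to 12: Luche reduction of 11 (NaBH4, CeCl3·7H2O, MeOH, −40 °C) should give the cyclobutenol F1 as a mixture of both C1 epimers. Acylation of this mixture with vinyl acetate under Burkholderia cepacia lipase (Amano PS) in tert-butyl methyl ether is expected, by the empirical rule for secondary alcohols, to esterify the (1R) epimer to the (1R)-cyclobutenyl acetate F2 and to leave the (1S) alcohol, which after chromatography is 12.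

2. Step 8 (directed hydrogenation). Hydrogen uptake at the tetrasubstituted, aryl-conjugated alkene may be slow, and the directing effect may be eroded by competing iridium-hydride isomerisation of the allylic alcohol. Fallback for step 8, from 11 back to 14, relying on steric instead of directed delivery: reduction of 11 with the antipodal (S)-2-methyl-CBS-oxazaborolidine and BH3·SMe2 should give the (1R)-cyclobutenol F3 in place of 12. TESCl and imidazole in CH2Cl2 should convert it into the (1R)-cyclobutenyl triethylsilyl ether F4, whose bulky silyloxy group shields one face of the ring. Heterogeneous hydrogenation (H2, Pt/C, EtOAc, rt; platinum chosen so that the phenyl ring is not reduced) should then add both hydrogens anti to the silyloxy group and give the all-cis (1R,2S,3S)-cyclobutyl triethylsilyl ether F5. PPTS in MeOH at 0 °C should remove the triethylsilyl group in the presence of the secondary TBS ether to give the all-cis (1R,2S,3S)-cyclobutanol F6, which differs from 13 only at the carbinol carbon, and buffered Dess–Martin oxidation as in step 9 then gives 14.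

3. Step 12 (Stiles carboxylation at 130 °C). Prolonged heating with the basic magnesium reagent may cause incomplete carboxylation or epimerisation of the cis acid at C4. Fallback for step 12, from 17 back to 20 with steps 12 and 13 bypassed, by kinetic enolate aminomethylation at low temperature: the dianion of 17 (LiN(SiMe3)2, 2.2 equiv, THF, −78 °C) is trapped with Eschenmoser's salt (Me2N=CH2 iodide) to give the α-(dimethylaminomethyl) lactone acid F7 as a mixture at the new centre. Quaternisation with MeI in MeOH over NaHCO3 should give the trimethylammonium iodide F8, and stirring with aqueous NaHCO3 followed by mild acidification should effect elimination of trimethylamine to 20.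

**Further compounds**

F1 | step 7 | (1RS)-2-[(14S)-14-(tert-butyldimethylsilyloxy)pentadecyl]-3-phenylcyclobut-2-en-1-ol (both C1 epimers) | C1C(O)C(CCCCCCCCCCCCC[C@H](C)O[Si](C)(C)C(C)(C)C)=C1c1ccccc1
F2 | step 7 | (1R)-2-[(14S)-14-(tert-butyldimethylsilyloxy)pentadecyl]-3-phenylcyclobut-2-en-1-yl acetate | C1[C@@H](OC(C)=O)C(CCCCCCCCCCCCC[C@H](C)O[Si](C)(C)C(C)(C)C)=C1c1ccccc1
F3 | step 8 | (1R)-2-[(14S)-14-(tert-butyldimethylsilyloxy)pentadecyl]-3-phenylcyclobut-2-en-1-ol | C1[C@@H](O)C(CCCCCCCCCCCCC[C@H](C)O[Si](C)(C)C(C)(C)C)=C1c1ccccc1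
F4 | step 8 | (1R)-2-[(14S)-14-(tert-butyldimethylsilyloxy)pentadecyl]-3-phenylcyclobut-2-en-1-yl triethylsilyl ether | C1[C@@H](O[Si](CC)(CC)CC)C(CCCCCCCCCCCCC[C@H](C)O[Si](C)(C)C(C)(C)C)=C1c1ccccc1
F5 | step 8 | (1R,2S,3S)-2-[(14S)-14-(tert-butyldimethylsilyloxy)pentadecyl]-3-phenylcyclobutyl triethylsilyl ether (all-cis) | C1[C@@H](O[Si](CC)(CC)CC)[C@@H](CCCCCCCCCCCCC[C@H](C)O[Si](C)(C)C(C)(C)C)[C@H]1c1ccccc1
F6 | step 8 | (1R,2S,3S)-2-[(14S)-14-(tert-butyldimethylsilyloxy)pentadecyl]-3-phenylcyclobutan-1-ol (all-cis) | C1[C@@H](O)[C@@H](CCCCCCCCCCCCC[C@H](C)O[Si](C)(C)C(C)(C)C)[C@H]1c1ccccc1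
F7 | step 12 | (2S,3S)-4-[(dimethylamino)methyl]-2-[(14S)-14-(tert-butyldimethylsilyloxy)pentadecyl]-5-oxooxolane-3-carboxylic acid (C4 undefined) | CN(C)CC1C(=O)O[C@@H](CCCCCCCCCCCCC[C@H](C)O[Si](C)(C)C(C)(C)C)[C@H]1C(=O)O
F8 | step 12 | {(4S,5S)-4-carboxy-5-[(14S)-14-(tert-butyldimethylsilyloxy)pentadecyl]-2-oxooxolan-3-yl}methyl(trimethyl)ammonium iodide | C[N+](C)(C)CC1C(=O)O[C@@H](CCCCCCCCCCCCC[C@H](C)O[Si](C)(C)C(C)(C)C)[C@H]1C(=O)O.[I-]
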